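**Retrosynthetic overview**
- The cis-disposed C15 acid and C16 acetate are made by oxidising C15 last, from the (13Z)-allylic alcohol that already carries both acetates, so the lactonisable cis hydroxy acid is never exposed.
- That alcohol comes from the 15,16,19-triacetate by lipase hydrolysis of the least hindered (C15) ester. The triol comes from reductive opening of the butenolide of andrograpanin, which fixes 13Z.
- The C3 oxygen is removed by radical fragmentation of a 3,19-cyclic thionocarbonate of 14-deoxyandrographolide.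
- The C14 oxygen is removed by SN2' hydride displacement of the C14 acetate of andrographolide triacetate, which moves the alkene from C12=C13 to C13=C14.
- No ring is formed. Rings A and B, the 8(17)-alkene and all four stereocentres (C4, C5, C9, C10) come intact from andrographolide; the lactone is the only ring changed (it is opened).

Assumption: andrographolide, a bulk commercial ent-labdane, is accepted as the commercially available starting material; its C4, C5, C9 and C10 configurations are those of the target.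

**Route**

Step 1
Reactants: 1 andrographolide
Product: 2 3,14,19-tri-O-acetylandrographolide
Conditions: Ac2O (6 equiv), pyridine, 0 °C to rt
Reagents that add atoms: acetic anhydride, CC(=O)OC(C)=O
Why: Pyridine-mediated acetylation (esterification) of all three hydroxyls turns the C14 oxygen into the leaving group needed next and touches no stereocentre.

Step 2
Reactants: 2 3,14,19-tri-O-acetylandrographolide
Product: 3 3,19-di-O-acetyl-14-deoxyandrographolide
Conditions: NaBH4 (1.2 equiv), THF/t-BuOH (4:1), −10 to 0 °C; aq. NH4Cl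
Reagents that add atoms: none
Why: SN2' reduction of a Morita–Baylis–Hillman-type acetate: hydride adds in conjugate fashion to C12 of the alkylidene lactone and the enolate expels the C14 acetate (E1cB), which places the alkene at C13=C14 and deletes the C14 stereocentre while the alkyl acetates and the 8(17)-alkene are inert to borohydride.

Step 3
Reactants: 3 3,19-di-O-acetyl-14-deoxyandrographolide
Product: 4 14-deoxyandrographolide
Conditions: K2CO3 (0.5 equiv), MeOH, 0 °C to rt, argon; AcOH quench
Reagents that add atoms: none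
Why: Base-catalysed transesterification (methanolysis) frees the 3,19-diol, and any transient methanolysis of the butenolide recloses on neutralisation.

Step 4
Reactants: 4 14-deoxyandrographolide
Product: 5 14-deoxyandrographolide 3,19-cyclic thionocarbonate
Conditions: 1,1'-thiocarbonyldiimidazole (1.5 equiv), DMAP (0.1 equiv), toluene, 80 °C
Reagents that add atoms: 1,1'-thiocarbonyldiimidazole, S=C(n1ccnc1)n1ccnc1
Why: Thiocarbonylation of the 1,3-diol (equatorial 3-OH, axial CH2OH on C4) closes a six-membered cyclic thionocarbonate, the same ring that the 3,19-acetals of this diol form readily.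

Step 5
Reactants: 5 14-deoxyandrographolide 3,19-cyclic thionocarbonate
Product: 7 andrograpanin, via stannyl thiocarbonate 6 (not isolated)
Conditions: Bu3SnH (1.5 equiv, slow addition), AIBN (0.2 equiv), toluene, 110 °C; then KF, MeOH/H2O, rt
Reagents that add atoms: none
Why: Barton–McCombie-type radical deoxygenation: the stannyl radical adds to C=S and the adduct fragments towards the more stable secondary C3 radical (not the primary C19 radical), which is reduced by Bu3SnH, and fluoride then frees the C19 hydroxyl.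

Step 6
Reactants: 7 andrograpanin
Product: 8 (13Z)-ent-labda-8(17),13-diene-15,16,19-triol
Conditions: i-Bu2AlH (6 equiv), CH2Cl2, −78 to 0 °C; aq. KNaC4H4O6
Reagents that add atoms: none
Why: 1,2-Hydride reduction of the butenolide (lactone to diol through the lactol) without conjugate reduction; the ring holds C15 and C16 cis, so only the 13Z diol can form.

Step 7
Reactants: 8 (13Z)-ent-labda-8(17),13-diene-15,16,19-triol
Product: 9 (13Z)-ent-labda-8(17),13-diene-15,16,19-triyl triacetate
Conditions: Ac2O (6 equiv), pyridine, DMAP (0.1 equiv), CH2Cl2, rt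
Reagents that add atoms: acetic anhydride, CC(=O)OC(C)=O
Why: DMAP-catalysed exhaustive acetylation is forcing enough for the neopentyl C19 hydroxyl and leaves the alkenes alone.

Step 8
Reactants: 9 (13Z)-ent-labda-8(17),13-diene-15,16,19-triyl triacetate
Product: 10 (13Z)-16,19-diacetoxy-ent-labda-8(17),13-dien-15-ol
Conditions: Burkholderia cepacia lipase (Amano PS), 0.1 M KH2PO4/K2HPO4 buffer pH 7.0/acetone (9:1), 30 °C, stopped after one equivalent of acid is released
Reagents that add atoms: none
Why: Lipase-catalysed regioselective ester hydrolysis: in diacetates of 2-substituted (Z)-but-2-ene-1,4-diols the enzyme cleaves the ester remote from the substituent (C15), leaving the C16 acetate next to the fully substituted alkene carbon and the neopentyl C19 acetate.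

Step 9
Reactants: 10 (13Z)-16,19-diacetoxy-ent-labda-8(17),13-dien-15-ol
Product: 11 (13Z)-16,19-diacetoxy-ent-labda-8(17),13-dien-15-al
Conditions: Dess–Martin periodinane (1.3 equiv), NaHCO3, CH2Cl2, 0 °C; aq. Na2S2O3/NaHCO3
Reagents that add atoms: none
Why: Dess–Martin oxidation of the allylic alcohol under buffered, non-enolising conditions gives the (Z)-enal without geometric isomerisation or acetate loss.

Step 10
Reactants: 11 (13Z)-16,19-diacetoxy-ent-labda-8(17),13-dien-15-al
Product: 12 (13Z)-16,19-diacetoxy-ent-labda-8(17),13-dien-15-oic acid (target)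
Conditions: NaClO2 (3 equiv), NaH2PO4 (3 equiv), 2-methyl-2-butene (20 equiv), t-BuOH/H2O (4:1), 0 °C
Reagents that add atoms: sodium chlorite, [Na+].[O-]Cl=O
Why: Pinnick oxidation takes the enal to the acid at about pH 4 with retention of the 13Z geometry, the acetates are untouched and the scavenger alkene keeps the 8(17)-methylene from being chlorinated.

**Compound list**

1 | andrographolide, (3R,4R,5S,9R,10S,12E,14S)-3,14,19-trihydroxy-ent-labda-8(17),12-dien-16,15-olide | C=C1CC[C@@H]2[C@](C)(CO)[C@H](O)CC[C@@]2(C)[C@@H]1C/C=C1/C(=O)OC[C@H]1O | starting material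
2 | 3,14,19-tri-O-acetylandrographolide (3R,4R,5S,9R,10S,12E,14S) | C=C1CC[C@@H]2[C@](C)(COC(C)=O)[C@H](OC(C)=O)CC[C@@]2(C)[C@@H]1C/C=C1/C(=O)OC[C@H]1OC(C)=O | intermediate
3 | 3,19-di-O-acetyl-14-deoxyandrographolide, (3R,4R,5S,9R,10S)-3,19-diacetoxy-ent-labda-8(17),13-dien-16,15-olide | C=C1CC[C@@H]2[C@](C)(COC(C)=O)[C@H](OC(C)=O)CC[C@@]2(C)[C@@H]1CCC1=CCOC1=O | intermediate
4 | 14-deoxyandrographolide, (3R,4R,5S,9R,10S)-3,19-dihydroxy-ent-labda-8(17),13-dien-16,15-olide | C=C1CC[C@@H]2[C@](C)(CO)[C@H](O)CC[C@@]2(C)[C@@H]1CCC1=CCOC1=O | intermediate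
5 | 14-deoxyandrographolide 3,19-cyclic thionocarbonate (1,3-dioxane-2-thione across O3–C3–C4–C19–O19; 3R,4R,5S,9R,10S) | C=C1CC[C@@H]2[C@]3(C)COC(=S)O[C@@H]3CC[C@@]2(C)[C@@H]1CCC1=CCOC1=O | intermediate
6 | 19-O-[(tributylstannylsulfanyl)carbonyl]andrograpanin (4R,5S,9R,10S), not isolated | C=C1CC[C@@H]2[C@](C)(COC(=O)S[Sn](CCCC)(CCCC)CCCC)CCC[C@@]2(C)[C@@H]1CCC1=CCOC1=O | intermediate
7 | andrograpanin, (4R,5S,9R,10S)-19-hydroxy-ent-labda-8(17),13-dien-16,15-olide | C=C1CC[C@@H]2[C@](C)(CO)CCC[C@@]2(C)[C@@H]1CCC1=CCOC1=O | intermediate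
8 | (4R,5S,9R,10S,13Z)-ent-labda-8(17),13-diene-15,16,19-triol | C=C1CC[C@@H]2[C@](C)(CO)CCC[C@@]2(C)[C@@H]1CC/C(=C/CO)CO | intermediate
9 | (4R,5S,9R,10S,13Z)-ent-labda-8(17),13-diene-15,16,19-triyl triacetate | C=C1CC[C@@H]2[C@](C)(COC(C)=O)CCC[C@@]2(C)[C@@H]1CC/C(=C/COC(C)=O)COC(C)=O | intermediate
10 | (4R,5S,9R,10S,13Z)-16,19-diacetoxy-ent-labda-8(17),13-dien-15-ol | C=C1CC[C@@H]2[C@](C)(COC(C)=O)CCC[C@@]2(C)[C@@H]1CC/C(=C/CO)COC(C)=O | intermediate
11 | (4R,5S,9R,10S,13Z)-16,19-diacetoxy-ent-labda-8(17),13-dien-15-al | C=C1CC[C@@H]2[C@](C)(COC(C)=O)CCC[C@@]2(C)[C@@H]1CC/C(=C/C=O)COC(C)=O | intermediate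
12 | (4R,5S,9R,10S,13Z)-16,19-diacetoxy-ent-labda-8(17),13-dien-15-oic acid | C=C1CC[C@@H]2[C@](C)(COC(C)=O)CCC[C@@]2(C)[C@@H]1CC/C(=C/C(=O)O)COC(C)=O | target

**Step count and risks**

Total steps: 10. Longest linear sequence: 10 (the route is linear from 1).

Step 2 (SN2' hydride reduction) may over-reduce the new butenolide or attack the lactone carbonyl. The fallback sets out from 1 and returns at 4. Compound 1 is treated with 2,2-dimethoxypropane and pyridinium p-toluenesulfonate to give andrographolide 3,19-acetonide F1. A Myers reductive allylic transposition follows (2-nitrobenzenesulfonylhydrazide, PPh3, diethyl azodicarboxylate, THF, −30 °C to rt). Mitsunobu displacement at C14 gives the N-sulfonylhydrazine adduct F2, which loses the sulfinic acid to give the allylic diazene F3. Retro-ene loss of nitrogen from F3 delivers hydrogen to C12 and gives 14-deoxyandrographolide 3,19-acetonide F4. Aqueous acetic acid at rt then removes the acetonide to give 4.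

Step 5 (radical fragmentation of the cyclic thionocarbonate) may fragment partly towards C19 or be sluggish. The fallback sets out from 4 and returns at 8; here the regiochemistry is enforced by protection instead. Selective acetylation of the primary hydroxyl (Ac2O 1.1 equiv, pyridine, −20 °C) gives 19-O-acetyl-14-deoxyandrographolide F5. 1,1'-Thiocarbonyldiimidazole with DMAP in 1,2-dichloroethane at 80 °C gives the 3-O-(imidazol-1-ylthiocarbonyl) derivative F6. Bu3SnH and AIBN in toluene at 110 °C give 19-O-acetylandrograpanin F7. F7 is reduced under the conditions of step 6, with one more equivalent of i-Bu2AlH to cleave the acetate, to give 8.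

Step 8 (enzymatic regioselective deacetylation) may fail if the lipase does not accept the diterpenoid or hydrolyses the C16 ester as well. The fallback sets out from 8 and returns at 10. t-BuPh2SiCl (1.05 equiv) with imidazole in CH2Cl2 at −40 °C silylates the least hindered hydroxyl to give the 15-O-tert-butyldiphenylsilyl triol F8; the minor regioisomer is separated and recycled with Bu4NF. Ac2O, pyridine and DMAP give the silyl ether diacetate F9. HF·pyridine in THF/pyridine at 0 °C removes the silyl group to give 10.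

**Further compounds**

F1 | step 2 | andrographolide 3,19-acetonide | C=C1CC[C@@H]2[C@]3(C)COC(C)(C)O[C@@H]3CC[C@@]2(C)[C@@H]1C/C=C1/C(=O)OC[C@H]1O
F2 | step 2 | N-sulfonylhydrazine adduct, C14-inverted N-amino-N-(2-nitrobenzenesulfonyl) derivative of F1 (not isolated) | C=C1CC[C@@H]2[C@]3(C)COC(C)(C)O[C@@H]3CC[C@@]2(C)[C@@H]1C/C=C1/C(=O)OC[C@@H]1N(N)S(=O)(=O)c1ccccc1[N+](=O)[O-]
F3 | step 2 | allylic diazene at C14 (not isolated) | C=C1CC[C@@H]2[C@]3(C)COC(C)(C)O[C@@H]3CC[C@@]2(C)[C@@H]1C/C=C1/C(=O)OC[C@@H]1N=N
F4 | step 2 | 14-deoxyandrographolide 3,19-acetonide | C=C1CC[C@@H]2[C@]3(C)COC(C)(C)O[C@@H]3CC[C@@]2(C)[C@@H]1CCC1=CCOC1=O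
F5 | step 5 | 19-O-acetyl-14-deoxyandrographolide | C=C1CC[C@@H]2[C@](C)(COC(C)=O)[C@H](O)CC[C@@]2(C)[C@@H]1CCC1=CCOC1=O
F6 | step 5 | 19-O-acetyl-3-O-(imidazol-1-ylthiocarbonyl)-14-deoxyandrographolide | C=C1CC[C@@H]2[C@](C)(COC(C)=O)[C@H](OC(=S)n3ccnc3)CC[C@@]2(C)[C@@H]1CCC1=CCOC1=O
F7 | step 5 | 19-O-acetylandrograpanin | C=C1CC[C@@H]2[C@](C)(COC(C)=O)CCC[C@@]2(C)[C@@H]1CCC1=CCOC1=O
F8 | step 8 | (13Z)-15-(tert-butyldiphenylsilyloxy)-ent-labda-8(17),13-diene-16,19-diol | C=C1CC[C@@H]2[C@](C)(CO)CCC[C@@]2(C)[C@@H]1CC/C(=C/CO[Si](c1ccccc1)(c1ccccc1)C(C)(C)C)CO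
F9 | step 8 | (13Z)-15-(tert-butyldiphenylsilyloxy)-ent-labda-8(17),13-diene-16,19-diyl diacetate | C=C1CC[C@@H]2[C@](C)(COC(C)=O)CCC[C@@]2(C)[C@@H]1CC/C(=C/CO[Si](c1ccccc1)(c1ccccc1)C(C)(C)C)COC(C)=O
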